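## Retrosynthetic overview

1. Rings are lettered A to G from the 2,4,6-trihydroxyphenyl end. The plan rests on rings C and E (O-aryl at positions 1 and 6, H at 2, OH at 3 to 5). Their adjacent oxygenated carbons C1-C6-C5-C4 and E6-E5-E4-E3 are each a squarate core, and both rings hang on ring D through D1-O-C6 and D4-O-E1.
2. Last disconnections: the eighteen O-alkyl groups (BBr3), then the diaryl ether bonds E6-O-F1 and C1-O-B4. These lead back to an F-G bromide, an A-B iodide and a C-D-E trimer whose only free phenols are C1-OH and E6-OH.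
3. Key disconnection: bonds C1-C2 and E1-E6 are cut together, which gives a ring D bis(4-alkenylcyclobutenone). In the forward direction this is two 4π openings followed by two 6π closures (double Moore rearrangement).
4. The precursor is built on ring D. D4-O carries an acetylide that adds to dimethyl squarate, followed by O-methylation and cis semihydrogenation. D1-O is acylated by methyl squarate chloride, and the mixed squarate takes 1-ethoxyvinyllithium.
5. Ring order: A, B, D, F and G are bought as benzenoid units. C and E are formed at the same time in the key step, and no other ring is made.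

Key step: step 10

Remark on the chemistry: the target has no stereocentre, the two quaternary cyclobutenone carbons form racemic and unrelated, so the bis(cyclobutenone) is used as its diastereomer mixture, and the aryloxyvinyl arm is made as the Z enol ether through an acetylide, because a trans-2-aryloxyvinyllithium holds Li and OAr antiperiplanar and should fragment to acetylene and lithium aryloxide, while the alkene geometry is not recorded in the aromatic product.

## Route

Step 1
Reactants: 1 2,6-dimethoxyhydroquinone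
Product: 2 2,6-dimethoxy-4-(triisopropylsilyloxy)phenol
Conditions: TIPSCl (1.05 equiv), imidazole, DMF, 0 °C to rt, Ar
Reagents that add atoms: chlorotriisopropylsilane CC(C)[Si](Cl)(C(C)C)C(C)C
Why: Silylation of a phenol with a bulky chlorosilane should take place at the D1 hydroxyl, which has two ortho hydrogens, and leave the D4 hydroxyl, which is flanked and hydrogen-bonded by both methoxy groups.

Step 2
Reactants: 2 2,6-dimethoxy-4-(triisopropylsilyloxy)phenol; 3 trichloroethylene
Product: 5 {4-[(E)-1,2-dichloroethenoxy]-3,5-dimethoxyphenoxy}triisopropylsilane, via dichloroacetylene 4 (not isolated)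
Conditions: K2CO3 (dry), DMF, 70 °C
Reagents that add atoms: none
Why: Base-induced dehydrochlorination of 3 gives 4, to which the D4 phenoxide adds in anti fashion (nucleophilic vinylation by elimination-addition), and this fixes the E geometry of the dichlorovinyl ether.

Step 3
Reactants: 5 dichlorovinyl ether of ring D; 6 dimethyl squarate
Product: 10 4-{[2,6-dimethoxy-4-(triisopropylsilyloxy)phenoxy]ethynyl}-2,3,4-trimethoxycyclobut-2-en-1-one (racemic), via chloroethynyl ether 7 (not isolated), via lithium aryloxyacetylide 8 (not isolated), via lithium carbinolate 9 (not isolated)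
Conditions: n-BuLi (2.05 equiv), THF, -78 to -40 °C; cannulated into 6 (1.2 equiv), THF, -78 °C; MeOTf, -78 to 0 °C; NaHCO3 aq
Reagents that add atoms: methyl triflate COS(=O)(=O)C(F)(F)F
Why: Dehydrochlorination and Cl/Li exchange unmask an acetylide that has no β-elimination pathway, it undergoes 1,2-addition to one of the two equivalent squarate carbonyls and the alkoxide is O-methylated in the flask; the quaternary carbon forms racemic, which is harmless because it becomes sp2 in step 10.

Step 4
Reactants: 10 alkynylcyclobutenone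
Product: 11 4-{(Z)-2-[2,6-dimethoxy-4-(triisopropylsilyloxy)phenoxy]ethenyl}-2,3,4-trimethoxycyclobut-2-en-1-one (racemic)
Conditions: H2 (1 atm), Pd/CaCO3 poisoned with Pb(OAc)2, quinoline, EtOAc, rt
Reagents that add atoms: none
Why: Syn delivery of hydrogen on poisoned palladium (Lindlar-type semihydrogenation of an ynol ether) sets the Z enol ether, while the tetrasubstituted ring alkene is too hindered to be reduced.

Step 5
Reactants: 11 Z-alkenylcyclobutenone silyl ether
Product: 12 4-[(Z)-2-(4-hydroxy-2,6-dimethoxyphenoxy)ethenyl]-2,3,4-trimethoxycyclobut-2-en-1-one (racemic)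
Conditions: TBAF, AcOH (1:1), THF, 0 °C
Reagents that add atoms: none
Why: Fluoride cleaves the aryl silyl ether (desilylation), and the acetic acid buffer keeps the freed phenoxide from attacking the vinylogous ester.

Step 6
Reactants: 13 squaric acid
Product: 14 3,4-dichlorocyclobut-3-ene-1,2-dione
Conditions: (COCl)2 (2.2 equiv), DMF (cat.), CH2Cl2, reflux
Reagents that add atoms: oxalyl chloride ClC(=O)C(Cl)=O
Why: Vilsmeier-type chlorination converts the two vinylogous acid functions of squaric acid into vinylogous acid chlorides.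

Step 7
Reactants: 14 3,4-dichlorocyclobut-3-ene-1,2-dione
Product: 15 3-chloro-4-methoxycyclobut-3-ene-1,2-dione (methyl squarate chloride)
Conditions: MeOH (1.0 equiv), CH2Cl2, 0 °C to rt
Reagents that add atoms: methanol CO
Why: Addition-elimination with a single equivalent of methanol should stop at the ester chloride, because the new methoxy donor deactivates the remaining C-Cl position.

Step 8
Reactants: 12 ring D phenol with arm E; 15 methyl squarate chloride
Product: 16 3-methoxy-4-{3,5-dimethoxy-4-[(Z)-2-(1,2,3-trimethoxy-4-oxocyclobut-2-en-1-yl)ethenoxy]phenoxy}cyclobut-3-ene-1,2-dione (aryl methyl squarate)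
Conditions: i-Pr2NEt, CH2Cl2, -40 to 0 °C
Reagents that add atoms: none
Why: The D1 phenoxide displaces chloride from the vinylogous acid chloride by addition-elimination (O-acylation), a route chosen because direct exchange on dimethyl squarate would have to expel methoxide in preference to the better leaving aryloxide.

Step 9
Reactants: 16 aryl methyl squarate; 17 ethyl vinyl ether
Product: 20 4-(1-ethoxyethenyl)-3,4-dimethoxy-2-{3,5-dimethoxy-4-[(Z)-2-(1,2,3-trimethoxy-4-oxocyclobut-2-en-1-yl)ethenoxy]phenoxy}cyclobut-2-en-1-one (ring D bis(cyclobutenone); diastereomer mixture), via 1-ethoxyvinyllithium 18 (not isolated), via lithium carbinolate 19 (not isolated)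
Conditions: 17, t-BuLi, THF, -78 to 0 °C; then added slowly (1.0 equiv) to 16, THF, -95 °C; MeOTf, -78 to -20 °C; NaHCO3 aq; Et3N-deactivated silica
Reagents that add atoms: methyl triflate COS(=O)(=O)C(F)(F)F
Why: 1,2-Addition of an α-lithiated enol ether to a squarate ester should occur at the carbonyl next to the methoxy-bearing carbon, since that carbonyl is conjugated with the weaker aryloxy donor and is less shielded, and in preference to the arm E carbonyl, which lacks the activating neighbouring C=O and sits beside a quaternary carbon; the new quaternary centre forms without control and vanishes in step 10.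

Step 10
Reactants: 20 ring D bis(cyclobutenone)
Product: 23 5-ethoxy-2-[4-(2-hydroxy-3,4,5-trimethoxyphenoxy)-3,5-dimethoxyphenoxy]-3,4-dimethoxyphenol (C-D-E trimer; only C1-OH and E6-OH free), via bis(dienylketene) 21 (not isolated), via bis(cyclohexadienone) 22 (not isolated)
Conditions: degassed p-xylene (0.005 M), base-washed glassware, Ar, 138 °C
Reagents that add atoms: none
Why: Heat breaks the C(=O)-C(quaternary) bond of each cyclobutenone in a conrotatory 4π electrocyclic opening, and the selectivity the step needs, inward rotation of the alkenyl group, is secured by the 4-methoxy donor on the same carbon, which prefers to rotate outward. Each dienylketene arm of 21 then closes by a disrotatory 6π electrocyclisation in which the ketene carbon bonds to the alkene terminus: ring C forms through C1-C2 (CH2 terminus of the ethoxyvinyl arm, which supplies C3 and C2) and ring E through E6-E1 (aryloxy-bearing terminus of the other arm, which supplies E2 and E1). Enolisation of the two cyclohexa-2,4-dienone units of 22 makes the sequence irreversible and leaves hydroxyl groups only on the former ketene carbons, C1 and E6. The closest known reaction type is the Moore rearrangement of squarate-derived 4-alkenyl-4-alkoxycyclobutenones to hydroquinone monoethers, which here runs at two independent sites held para to each other on ring D, too far apart to interact. No stereocentre survives, because both quaternary carbons, the Z geometry and the transient sp3 carbon E1 of 22 all end as aromatic sp2 atoms, so every diastereomer of 20 converges on 23. The inward aryloxy group of the Z arm should slow the ring E closure, but the ketene terminus is linear and carries no inward substituent, ring opening is reversible and closure is the only sink, and high dilution suppresses capture of a ketene by phenol already formed.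

Step 11
Reactants: 24 2-iodo-1,3-dimethoxybenzene
Product: 26 (4-iodo-3,5-dimethoxyphenyl)boronic acid, via pinacol boronate 25 (not isolated)
Conditions: B2pin2 (0.6 equiv), [Ir(OMe)(cod)]2 (1.5 mol %), 4,4'-di-tert-butyl-2,2'-bipyridine (3 mol %), THF, 80 °C; then NaIO4, 1 M HCl, THF-H2O, rt
Reagents that add atoms: bis(pinacolato)diboron CC1(C)OB(OC1(C)C)B1OC(C)(C)C(C)(C)O1; water O
Why: Sterically governed iridium-catalysed C-H borylation reaches only the C-H bond that has no ortho substituent (para to iodine, the future B1), and periodate cleavage of the pinacol unit releases the boronic acid.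

Step 12
Reactants: 26 (4-iodo-3,5-dimethoxyphenyl)boronic acid; 27 2,4,6-trimethoxyphenol
Product: 28 2-(4-iodo-3,5-dimethoxyphenoxy)-1,3,5-trimethoxybenzene (A-B iodide, iodine on B4)
Conditions: Cu(OAc)2 (1 equiv), pyridine (5 equiv), 4 Å molecular sieves, CH2Cl2, dry air, rt
Reagents that add atoms: none
Why: Chan-Lam coupling joins a di-ortho-substituted phenol to an unhindered arylboronic acid at room temperature to form A1-O-B1 and leaves the C-I bond untouched.

Step 13
Reactants: 29 4-bromo-2,6-dimethoxyphenol; 30 3,4,5-trimethoxyphenylboronic acid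
Product: 31 5-bromo-1,3-dimethoxy-2-(3,4,5-trimethoxyphenoxy)benzene (F-G bromide, bromine on F1)
Conditions: Cu(OAc)2 (1 equiv), pyridine (5 equiv), 4 Å molecular sieves, CH2Cl2, dry air, rt
Reagents that add atoms: none
Why: Chan-Lam coupling of the flanked F4 phenol with the open G1 boronic acid forms F4-O-G1 under conditions that do not touch the aryl bromide.

Step 14
Reactants: 23 C-D-E trimer; 28 A-B iodide
Product: 32 A-B-C-D-E pentamer, fully O-alkylated except for the free E6-OH
Conditions: 28 (1.2 equiv), CuI (20 mol %), picolinic acid (40 mol %), K3PO4, DMSO, 100 °C, Ar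
Reagents that add atoms: none
Why: In this Ullmann-type C-O coupling the C1 phenoxide has one free ortho position whereas E6-O is flanked on both sides, so the di-ortho-methoxy iodide should form only the tri-ortho-substituted ether C1-O-B4, a tetra-ortho-substituted ether at E6 being out of reach.

Step 15
Reactants: 32 pentamer with free E6-OH; 31 F-G bromide
Product: 33 fully protected heptamer (seventeen OMe groups and one OEt group on C3)
Conditions: 31 (1.5 equiv), CuI (20 mol %), picolinic acid (40 mol %), K3PO4, DMSO, 110 °C, Ar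
Reagents that add atoms: none
Why: Ullmann-type C-O coupling of the remaining flanked E6 phenoxide with a bromide whose reacting carbon F1 has two ortho hydrogens is the hindered-phenol, open-halide pairing that this catalyst system handles.

Step 16
Reactants: 33 protected heptamer
Product: 34 CNP0292517.0 (target)
Conditions: BBr3 (40 equiv), CH2Cl2, -78 °C to rt, Ar; degassed H2O, 0 °C; Sephadex LH-20 under Ar
Reagents that add atoms: none
Why: Lewis acid-mediated cleavage of aryl alkyl ethers (BBr3 dealkylation) removes the seventeen methyl groups and the ethyl group by bromide attack at the alkyl carbon and leaves the six diaryl ether bonds intact because neither of their carbons is open to substitution, air being excluded because the pyrogallol-type rings oxidise easily.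

## Compound list

1 | 2,6-dimethoxyhydroquinone | COc1cc(O)cc(OC)c1O | starting material
2 | 2,6-dimethoxy-4-(triisopropylsilyloxy)phenol | COc1cc(O[Si](C(C)C)(C(C)C)C(C)C)cc(OC)c1O | intermediate
3 | trichloroethylene | ClC=C(Cl)Cl | starting material
4 | dichloroacetylene (not isolated) | ClC#CCl | intermediate
5 | {4-[(E)-1,2-dichloroethenoxy]-3,5-dimethoxyphenoxy}triisopropylsilane | Cl/C=C(/Cl)Oc1c(OC)cc(O[Si](C(C)C)(C(C)C)C(C)C)cc1OC | intermediate
6 | dimethyl squarate | COC1=C(OC)C(=O)C1=O | starting material
7 | [4-(chloroethynyloxy)-3,5-dimethoxyphenoxy]triisopropylsilane (not isolated) | ClC#COc1c(OC)cc(O[Si](C(C)C)(C(C)C)C(C)C)cc1OC | intermediate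
8 | lithium aryloxyacetylide of ring D (not isolated) | [Li]C#COc1c(OC)cc(O[Si](C(C)C)(C(C)C)C(C)C)cc1OC | intermediate
9 | lithium carbinolate of the acetylide-squarate adduct (not isolated, racemic) | [Li]OC1(C#COc2c(OC)cc(O[Si](C(C)C)(C(C)C)C(C)C)cc2OC)C(OC)=C(OC)C1=O | intermediate
10 | 4-{[2,6-dimethoxy-4-(triisopropylsilyloxy)phenoxy]ethynyl}-2,3,4-trimethoxycyclobut-2-en-1-one (racemic) | COC1=C(OC)C(OC)(C#COc2c(OC)cc(O[Si](C(C)C)(C(C)C)C(C)C)cc2OC)C1=O | intermediate
11 | 4-{(Z)-2-[2,6-dimethoxy-4-(triisopropylsilyloxy)phenoxy]ethenyl}-2,3,4-trimethoxycyclobut-2-en-1-one (racemic) | COC1=C(OC)C(OC)(/C=C\Oc2c(OC)cc(O[Si](C(C)C)(C(C)C)C(C)C)cc2OC)C1=O | intermediate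
12 | 4-[(Z)-2-(4-hydroxy-2,6-dimethoxyphenoxy)ethenyl]-2,3,4-trimethoxycyclobut-2-en-1-one (racemic) | COC1=C(OC)C(OC)(/C=C\Oc2c(OC)cc(O)cc2OC)C1=O | intermediate
13 | squaric acid | OC1=C(O)C(=O)C1=O | starting material
14 | 3,4-dichlorocyclobut-3-ene-1,2-dione | ClC1=C(Cl)C(=O)C1=O | intermediate
15 | 3-chloro-4-methoxycyclobut-3-ene-1,2-dione | COC1=C(Cl)C(=O)C1=O | intermediate
16 | aryl methyl squarate of ring D carrying arm E (racemic) | COC1=C(Oc2cc(OC)c(O/C=C\C3(OC)C(OC)=C(OC)C3=O)c(OC)c2)C(=O)C1=O | intermediate
17 | ethyl vinyl ether | C=COCC | starting material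
18 | 1-ethoxyvinyllithium (not isolated) | [Li]C(=C)OCC | intermediate
19 | lithium carbinolate of the ethoxyvinyl adduct (not isolated, diastereomer mixture) | C=C(OCC)C1(O[Li])C(OC)=C(Oc2cc(OC)c(O/C=C\C3(OC)C(OC)=C(OC)C3=O)c(OC)c2)C1=O | intermediate
20 | ring D bis(cyclobutenone), Z enol ether arm, diastereomer mixture (key-step precursor) | C=C(OCC)C1(OC)C(OC)=C(Oc2cc(OC)c(O/C=C\C3(OC)C(OC)=C(OC)C3=O)c(OC)c2)C1=O | intermediate
21 | bis(dienylketene) (not isolated) | C=C(OCC)\C(OC)=C(OC)/C(Oc1cc(OC)c(O/C=C\C(OC)=C(OC)/C(OC)=C=O)c(OC)c1)=C=O | intermediate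
22 | bis(cyclohexa-2,4-dienone) (not isolated, racemic at E1) | CCOC1=C(OC)C(OC)=C(Oc2cc(OC)c(OC3C=C(OC)C(OC)=C(OC)C3=O)c(OC)c2)C(=O)C1 | intermediate
23 | C-D-E trimer, 5-ethoxy-2-[4-(2-hydroxy-3,4,5-trimethoxyphenoxy)-3,5-dimethoxyphenoxy]-3,4-dimethoxyphenol (key-step product) | CCOc1cc(O)c(Oc2cc(OC)c(Oc3cc(OC)c(OC)c(OC)c3O)c(OC)c2)c(OC)c1OC | intermediate
24 | 2-iodo-1,3-dimethoxybenzene | COc1cccc(OC)c1I | starting material
25 | 2-(4-iodo-3,5-dimethoxyphenyl)-4,4,5,5-tetramethyl-1,3,2-dioxaborolane (not isolated) | COc1cc(B2OC(C)(C)C(C)(C)O2)cc(OC)c1I | intermediate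
26 | (4-iodo-3,5-dimethoxyphenyl)boronic acid | COc1cc(B(O)O)cc(OC)c1I | intermediate
27 | 2,4,6-trimethoxyphenol | COc1cc(OC)c(O)c(OC)c1 | starting material
28 | A-B iodide, 2-(4-iodo-3,5-dimethoxyphenoxy)-1,3,5-trimethoxybenzene | COc1cc(OC)c(Oc2cc(OC)c(I)c(OC)c2)c(OC)c1 | intermediate
29 | 4-bromo-2,6-dimethoxyphenol | COc1cc(Br)cc(OC)c1O | starting material
30 | 3,4,5-trimethoxyphenylboronic acid | COc1cc(B(O)O)cc(OC)c1OC | starting material
31 | F-G bromide, 5-bromo-1,3-dimethoxy-2-(3,4,5-trimethoxyphenoxy)benzene | COc1cc(Br)cc(OC)c1Oc1cc(OC)c(OC)c(OC)c1 | intermediate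
32 | A-B-C-D-E pentamer with free E6-OH | COc1cc(OC)c(Oc2cc(OC)c(Oc3cc(OCC)c(OC)c(OC)c3Oc3cc(OC)c(Oc4cc(OC)c(OC)c(OC)c4O)c(OC)c3)c(OC)c2)c(OC)c1 | intermediate
33 | protected heptamer (17 OMe, OEt on C3) | COc1cc(OC)c(Oc2cc(OC)c(Oc3cc(OCC)c(OC)c(OC)c3Oc3cc(OC)c(Oc4cc(OC)c(OC)c(OC)c4Oc4cc(OC)c(Oc5cc(OC)c(OC)c(OC)c5)c(OC)c4)c(OC)c3)c(OC)c2)c(OC)c1 | intermediate
34 | CNP0292517.0 | Oc1cc(O)c(Oc2cc(O)c(Oc3cc(O)c(O)c(O)c3Oc3cc(O)c(Oc4cc(O)c(O)c(O)c4Oc4cc(O)c(Oc5cc(O)c(O)c(O)c5)c(O)c4)c(O)c3)c(O)c2)c(O)c1 | target

## Step count and risks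

Total step count: 16. Longest linear sequence: 11 steps (1, 2, 3, 4, 5, 8, 9, 10, 14, 15, 16).

**Step 10.** The slower ring E closure may stall. The surviving ketene could then be intercepted by phenol already formed on another molecule, and the ethoxyvinyl group could be lost by adventitious hydrolysis during the long heating.

Fallback: the two rings are closed one after the other, so that no molecule ever holds a ketene and a free phenol of the other arm.
- Setting out from 11, thermolysis in degassed xylene closes ring E alone and should give the silylated D-E phenol F1.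
- The E6 hydroxyl is capped (BnBr, K2CO3, DMF) as the benzyl ether F2.
- TBAF/AcOH frees the D1 phenol F3.
- Acylation with 15 and i-Pr2NEt gives the aryl methyl squarate F4.
- Addition of 18 and methylation with MeOTf, now with no second carbonyl-bearing arm present, gives the monocyclobutenone F5.
- A second thermolysis closes ring C to the E6-benzylated trimer F6.
- Hydrogenolysis (H2, Pd/C, EtOAc) comes back to the route at 23.

**Step 14.** Activation of the electron-rich, doubly ortho-substituted C-I bond by copper may be too slow. In that case protodeiodination and oxidative decay of the bis(phenoxide) could take over.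

Fallback: ring B is brought in alone as an electron-poor partner and ring A is added last.
- Setting out from 23, the C1 phenoxide is coupled (CuI, picolinic acid, K3PO4, DMSO) with commercial 4-bromo-3,5-dimethoxybenzaldehyde, whose para formyl group makes B4 electron-poor. This gives the B-C-D-E aldehyde F7.
- Arylation of E6-OH with 31 under the conditions of step 15 gives the hexamer aldehyde F8.
- Baeyer-Villiger oxidation (mCPBA, CH2Cl2) gives the aryl formate F9.
- Methanolysis (K2CO3, MeOH) gives the B1 phenol F10.
- This unhindered phenol is joined to 2-iodo-1,3,5-trimethoxybenzene by Ullmann coupling, which has to form only a di-ortho-substituted ether, and the sequence comes back to the route at 33.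

**Step 9.** The vinyllithium may also attack the arm E carbonyl, or the squarate carbonyl next to the aryloxy carbon, or it may displace aryloxide.

Fallback: the arm E carbonyl is shielded as the neighbour of an alkoxide, and both carbinols are methylated together at the end.
- Setting out from 9, quenching with aqueous NH4Cl instead of MeOTf gives the alkynyl carbinol F11.
- Semihydrogenation as in step 4 gives the Z-alkenyl carbinol F12.
- TBAF/AcOH gives the phenol carbinol F13.
- Acylation of the more acidic phenol with 15 and i-Pr2NEt gives the hydroxy aryl methyl squarate F14.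
- Two equivalents of 18 at -95 °C first deprotonate the carbinol, which deactivates the adjacent carbonyl, and then add to the squarate to give the dilithium bis(carbinolate) F15.
- Excess MeOTf methylates both oxygens and comes back to the route at 20.

## Further compounds

F1 | step 10 | 6-[2,6-dimethoxy-4-(triisopropylsilyloxy)phenoxy]-2,3,4-trimethoxyphenol | COc1cc(Oc2c(OC)cc(O[Si](C(C)C)(C(C)C)C(C)C)cc2OC)c(O)c(OC)c1OC
F2 | step 10 | E6-benzyl ether of F1 | COc1cc(Oc2c(OC)cc(O[Si](C(C)C)(C(C)C)C(C)C)cc2OC)c(OCc2ccccc2)c(OC)c1OC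
F3 | step 10 | 4-(2-benzyloxy-3,4,5-trimethoxyphenoxy)-3,5-dimethoxyphenol | COc1cc(Oc2c(OC)cc(O)cc2OC)c(OCc2ccccc2)c(OC)c1OC
F4 | step 10 | aryl methyl squarate of the D-E dimer | COC1=C(Oc2cc(OC)c(Oc3cc(OC)c(OC)c(OC)c3OCc3ccccc3)c(OC)c2)C(=O)C1=O
F5 | step 10 | 4-(1-ethoxyethenyl)-3,4-dimethoxy-2-(D-E aryloxy)cyclobut-2-en-1-one (racemic) | C=C(OCC)C1(OC)C(OC)=C(Oc2cc(OC)c(Oc3cc(OC)c(OC)c(OC)c3OCc3ccccc3)c(OC)c2)C1=O
F6 | step 10 | C-D-E trimer with E6-OBn and free C1-OH | CCOc1cc(O)c(Oc2cc(OC)c(Oc3cc(OC)c(OC)c(OC)c3OCc3ccccc3)c(OC)c2)c(OC)c1OC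
F7 | step 14 | B-C-D-E tetramer with B1-CHO and free E6-OH | O=Cc1cc(OC)c(Oc2cc(OCC)c(OC)c(OC)c2Oc2cc(OC)c(Oc3cc(OC)c(OC)c(OC)c3O)c(OC)c2)c(OC)c1
F8 | step 14 | B-to-G hexamer with B1-CHO | O=Cc1cc(OC)c(Oc2cc(OCC)c(OC)c(OC)c2Oc2cc(OC)c(Oc3cc(OC)c(OC)c(OC)c3Oc3cc(OC)c(Oc4cc(OC)c(OC)c(OC)c4)c(OC)c3)c(OC)c2)c(OC)c1
F9 | step 14 | B-to-G hexamer B1 formate | O=COc1cc(OC)c(Oc2cc(OCC)c(OC)c(OC)c2Oc2cc(OC)c(Oc3cc(OC)c(OC)c(OC)c3Oc3cc(OC)c(Oc4cc(OC)c(OC)c(OC)c4)c(OC)c3)c(OC)c2)c(OC)c1
F10 | step 14 | B-to-G hexamer with free B1-OH | Oc1cc(OC)c(Oc2cc(OCC)c(OC)c(OC)c2Oc2cc(OC)c(Oc3cc(OC)c(OC)c(OC)c3Oc3cc(OC)c(Oc4cc(OC)c(OC)c(OC)c4)c(OC)c3)c(OC)c2)c(OC)c1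
F11 | step 9 | 4-hydroxy analogue of 10 (racemic) | COC1=C(OC)C(O)(C#COc2c(OC)cc(O[Si](C(C)C)(C(C)C)C(C)C)cc2OC)C1=O
F12 | step 9 | 4-hydroxy analogue of 11, Z (racemic) | COC1=C(OC)C(O)(/C=C\Oc2c(OC)cc(O[Si](C(C)C)(C(C)C)C(C)C)cc2OC)C1=O
F13 | step 9 | 4-hydroxy analogue of 12, Z (racemic) | COC1=C(OC)C(O)(/C=C\Oc2c(OC)cc(O)cc2OC)C1=O
F14 | step 9 | 4-hydroxy analogue of 16, Z (racemic) | COC1=C(Oc2cc(OC)c(O/C=C\C3(O)C(OC)=C(OC)C3=O)c(OC)c2)C(=O)C1=O
F15 | step 9 | dilithium bis(carbinolate), Z (not isolated, diastereomer mixture) | C=C(OCC)C1(O[Li])C(OC)=C(Oc2cc(OC)c(O/C=C\C3(O[Li])C(OC)=C(OC)C3=O)c(OC)c2)C1=O
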